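**Retrosynthetic overview**

1. Ring numbering: C1 is the ketone next to the carbinol, C2 bears the acyl group, C3 is the enol carbon, C4 and C5 are CH2, and C6 is the (S)-carbinol. Enabling feature: C2 is bonded to three carbonyl-level carbons (exocyclic acyl carbon, C1, C3), and the C6 oxygen stands 1,4 to C3 along C6–C5–C4–C3. The unit O–C6–C5–C4–C3 is therefore a latent γ-butyrolactone ring.
2. Key disconnection: the exocyclic acyl carbon–C2 bond and the C2–C3 bond are both cut. This leads to (E)-hexadec-14-enal and (S)-5-(2-diazoacetyl)-γ-butyrolactone. The diazo group is a traceless activator of C2. The lactone is a temporary ring that stores C3 as the acyl donor and holds the C6 oxygen.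
3. Order of rings: the γ-lactone comes first, from (S)-glutamic acid with retention. The key step closes the carbocycle through a transient 7-oxabicyclo[2.2.1]heptane. Its C3–O bridge bond then breaks, so only the cyclohexane ring remains.
4. Side chain: a C6 + C10 copper-catalysed alkyl–alkyl coupling joins (E)-hex-4-en-1-ol (as its bromide) to methyl 10-bromodecanoate, followed by ester-to-aldehyde reduction.
5. The route is convergent and uses no protecting groups. The only stereocentre comes from the chiral pool, and none of its bonds to C, H or O is broken after step 1.

Key step: step 7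

Assumption: the target is a β-triketone whose enol tautomers interconvert rapidly, so the drawn tautomer stands for the equilibrium mixture and C6 is the only stereocentre.

**Step 1**
Reactants: 1 (S)-glutamic acid
Product: 2 (S)-5-oxotetrahydrofuran-2-carboxylic acid
Conditions: NaNO2 (1.5 equiv), 2 M aq HCl, 0 °C → rt; evaporation, EtOAc extraction, recrystallisation
Reagents that add atoms: none
Why: Diazotisation of an α-amino acid proceeds with double inversion (the α-carboxylate displaces N2, then the γ-carboxyl group closes the five-membered lactone at the same carbon), so the (S) centre of 1 should appear in 2 with net retention and becomes C6 of the target.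

**Step 2**
Reactants: 2 (S)-5-oxotetrahydrofuran-2-carboxylic acid
Product: 3 (S)-5-oxotetrahydrofuran-2-carbonyl chloride
Conditions: (COCl)2 (1.2 equiv), DMF (cat.), CH2Cl2, 0 °C → rt
Reagents that add atoms: oxalyl chloride, O=C(Cl)C(=O)Cl
Why: Acid chloride formation with oxalyl chloride and catalytic DMF (Vilsmeier-type activation) runs without amine base, so neither ketene formation nor enolisation should erode the α-oxygenated stereocentre, and the lactone is inert.

**Step 3**
Reactants: 3 (S)-5-oxotetrahydrofuran-2-carbonyl chloride
Product: 4 (S)-5-(2-diazoacetyl)dihydrofuran-2(3H)-one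
Conditions: TMSCHN2 (2 equiv, 2 M in Et2O), THF–MeCN 1:1, 0 °C
Reagents that add atoms: (trimethylsilyl)diazomethane, C[Si](C)(C)C=[N+]=[N-]
Why: Acylation of a diazoalkane as in the first stage of the Arndt–Eistert sequence: the diazo carbon attacks the acid chloride, far more electrophilic than the lactone, and chloride takes the silyl group, so that no base is needed and the stereocentre is untouched.

**Step 4**
Reactants: 5 (E)-hex-4-en-1-ol
Product: 6 (E)-6-bromohex-2-ene
Conditions: CBr4 (1.1 equiv), PPh3 (1.15 equiv), CH2Cl2, 0 °C
Reagents that add atoms: carbon tetrabromide, BrC(Br)(Br)Br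
Why: Appel reaction, an SN2 displacement at the primary carbinol carbon under neutral conditions that leaves the remote (E)-alkene unchanged.

**Step 5**
Reactants: 6 (E)-6-bromohex-2-ene; 7 methyl 10-bromodecanoate
Product: 9 methyl (E)-hexadec-14-enoate, via hexenyl Grignard reagent 8 (not isolated)
Conditions: 6, Mg (1.3 equiv), THF, 35 °C; the solution is added slowly to 7, Li2CuCl4 (3 mol %), NMP (4 equiv), THF, 0 → 20 °C
Reagents that add atoms: none
Why: Kochi-type copper-catalysed cross-coupling of a primary alkyl Grignard reagent with a primary alkyl bromide, which in the presence of NMP is known to outrun addition to an ester, joins the C6 and C10 pieces without touching the alkene geometry.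

**Step 6**
Reactants: 9 methyl (E)-hexadec-14-enoate
Product: 10 (E)-hexadec-14-enal
Conditions: i-Bu2AlH (1.05 equiv), CH2Cl2, −78 °C; MeOH, then aq potassium sodium tartrate
Reagents that add atoms: none
Why: Partial reduction of an ester with i-Bu2AlH: the tetrahedral aluminium hemiacetal persists at −78 °C and releases the aldehyde only on quenching, and the isolated alkene is not hydroaluminated at this temperature.

**Step 7**
Reactants: 4 (S)-5-(2-diazoacetyl)dihydrofuran-2(3H)-one; 10 (E)-hexadec-14-enal
Product: 13 (6S)-2-[(E)-hexadec-14-enoyl]-3,6-dihydroxycyclohex-2-en-1-one, via diketo lactone 11 (not isolated), via oxa-bridged bicyclic adduct 12 (not isolated)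
Conditions: 4 (1.1 equiv), 10 (1.0 equiv), SnCl2 (15 mol %), CH2Cl2, 0 °C → rt until N2 evolution ends; then DBU (2.5 equiv), MeCN, CH2Cl2 distilled off, 25 → 60 °C, Ar; cold 1 M HCl to pH 3
Reagents that add atoms: none
Why: Proposed new method: SnCl2 activates aldehyde 10 toward attack by the nucleophilic diazo carbon of 4, and a 1,2-hydride shift with loss of N2 (Roskamp-type homologation, known for aldehydes with α-diazoketones) forges the acyl carbon–C2 bond, raises the aldehyde carbon to the ketone level and gives 1,3-diketone 11 before any base has met the C6 stereocentre. DBU then removes only the C2–H of 11, and the enolate carbon adds across the lactone to its carbonyl C3; because the enolate double bond that reacts is the one to the newly installed exocyclic acyl group, both rings closed by this bond, the six-membered carbocycle C1–C6 and the five-membered ring C1–C2–C3–O–C6, form in the favoured (enolexo)-exo-trig mode, whereas the unacylated methyl ketone enolate would face a disfavoured 5-(enolendo) closure. The resulting 7-oxabicyclo[2.2.1]heptane alkoxide 12 is strained and collapses by breaking its C3–O bridge bond, which expels the C6 oxygen as the free alcohol, and proton transfer to the triketonate (several pK units more acidic than 11) makes the sequence irreversible, so that O-acylated or enol-lactone isomers should funnel to the same sink. The closest known reaction types for this second stage are the Dieckmann cyclisation of 5,7-dioxo esters to 2-acylcyclohexane-1,3-diones, the Lacey–Dieckmann synthesis of 3-acyltetronic and 3-acyltetramic acids and the base-induced enol-lactone to cyclic 1,3-dione rearrangement; new is the use of an intact γ-lactone as the acyl donor across its own ring. No lasting stereocentre is created: in 12 the configuration at C3 is dictated by C6, since the two-atom C1–C2 arm can reach only the lactone face on which it stands, the C2 centre vanishes on enolisation, and C6 stays (S) because none of its bonds is broken and its proton is shielded from DBU by the adjacent enolate charge. The selectivities needed are hydride over alkyl shift in the first stage (typical of unbranched aliphatic aldehydes), C2–H over C6–H deprotonation (secured by the pKa gap between a 1,3-diketone and an α-acyloxy ketone) and inertness of the remote (E)-alkene (no carbenoid-forming metal is present).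

**Compound list**

1 | (S)-glutamic acid | N[C@@H](CCC(=O)O)C(=O)O | starting material
2 | (S)-5-oxotetrahydrofuran-2-carboxylic acid | OC(=O)[C@@H]1CCC(=O)O1 | intermediate
3 | (S)-5-oxotetrahydrofuran-2-carbonyl chloride | ClC(=O)[C@@H]1CCC(=O)O1 | intermediate
4 | (S)-5-(2-diazoacetyl)dihydrofuran-2(3H)-one | [N-]=[N+]=CC(=O)[C@@H]1CCC(=O)O1 | intermediate
5 | (E)-hex-4-en-1-ol | C/C=C/CCCO | starting material
6 | (E)-6-bromohex-2-ene | C/C=C/CCCBr | intermediate
7 | methyl 10-bromodecanoate | COC(=O)CCCCCCCCCBr | starting material
8 | (E)-hex-4-en-1-ylmagnesium bromide | C/C=C/CCC[Mg]Br | intermediate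
9 | methyl (E)-hexadec-14-enoate | C/C=C/CCCCCCCCCCCCC(=O)OC | intermediate
10 | (E)-hexadec-14-enal | C/C=C/CCCCCCCCCCCCC=O | intermediate
11 | (5S)-5-[(16E)-3-oxooctadec-16-enoyl]dihydrofuran-2(3H)-one | C/C=C/CCCCCCCCCCCCC(=O)CC(=O)[C@@H]1CCC(=O)O1 | intermediate
12 | (1S,4R)-3-[(E)-hexadec-14-enoyl]-4-hydroxy-7-oxabicyclo[2.2.1]heptan-2-one (present as its alkoxide, either configuration at C3 of the bicycle) | C/C=C/CCCCCCCCCCCCC(=O)C1C(=O)[C@@H]2CC[C@@]1(O)O2 | intermediate
13 | (6S)-2-[(E)-hexadec-14-enoyl]-3,6-dihydroxycyclohex-2-en-1-one | C/C=C/CCCCCCCCCCCCC(=O)C1=C(O)CC[C@H](O)C1=O | target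

**Step count**

Total step count: 7.
Longest linear sequence: 4 steps (1, 2, 3, 7 or 4, 5, 6, 7).

**Steps most likely to fail**

Step 7. The transannular addition may be too slow because of the strain of the bicyclic adduct. The diketo lactone would then linger under DBU at elevated temperature, with gradual epimerisation at C6 or decomposition.
- The fallback sets out from 4 and 10 and removes the temporary ring before the closure instead of using it.
- Only the SnCl2 coupling, which is known chemistry, is run, and 11 is isolated.
- NaOMe in MeOH then opens the lactone to the sodium enolate of methyl (4S,20E)-4-hydroxy-5,7-dioxodocos-20-enoate F1.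
- On warming, F1 closes by the classical open-chain Dieckmann cyclisation of a 5,7-dioxo ester, a 6-(enolexo)-exo-trig closure without a bicyclic adduct.
- The fallback comes back to the route at 13 after acidification.

Step 3. Adventitious HCl may capture the diazoketone, desilylation may be incomplete, or configuration may be lost through a ketene pathway.
- The fallback sets out from 3 and installs the diazo group by diazo transfer instead of diazoalkane acylation.
- Me2CuLi in Et2O at −78 °C converts 3 into (S)-5-acetyldihydrofuran-2(3H)-one F2.
- Kinetic deprotonation at the methyl group with LiN(SiMe3)2 at −78 °C, followed by trifluoroacetylation with CF3CO2CH2CF3, gives (S)-5-(4,4,4-trifluoro-3-oxobutanoyl)dihydrofuran-2(3H)-one F3.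
- Detrifluoroacetylative diazo transfer with MsN3, Et3N and H2O in MeCN comes back to the route at 4.

Step 5. The Grignard reagent may add to the ester, or homocouple, faster than it cross-couples.
- The fallback sets out from 6 (through its Grignard reagent 8) and uses an electrophile without a carbonyl group, so the oxidation level is set afterwards.
- Commercial 10-bromodecan-1-ol is protected with dihydropyran and PPTS as 2-[(10-bromodecyl)oxy]tetrahydro-2H-pyran F4.
- Li2CuCl4-catalysed coupling with 8 gives 2-{[(E)-hexadec-14-en-1-yl]oxy}tetrahydro-2H-pyran F5.
- PPTS in MeOH releases (E)-hexadec-14-en-1-ol F6.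
- Oxidation with Dess–Martin periodinane comes back to the route at 10, bypassing 9 and step 6.

**Further compounds**

F1 | step 7 | methyl (4S,20E)-4-hydroxy-5,7-dioxodocos-20-enoate | C/C=C/CCCCCCCCCCCCC(=O)CC(=O)[C@@H](O)CCC(=O)OC
F2 | step 3 | (S)-5-acetyldihydrofuran-2(3H)-one | CC(=O)[C@@H]1CCC(=O)O1
F3 | step 3 | (S)-5-(4,4,4-trifluoro-3-oxobutanoyl)dihydrofuran-2(3H)-one | O=C(CC(=O)C(F)(F)F)[C@@H]1CCC(=O)O1
F4 | step 5 | 2-[(10-bromodecyl)oxy]tetrahydro-2H-pyran | BrCCCCCCCCCCOC1CCCCO1
F5 | step 5 | 2-{[(E)-hexadec-14-en-1-yl]oxy}tetrahydro-2H-pyran | C/C=C/CCCCCCCCCCCCCOC1CCCCO1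
F6 | step 5 | (E)-hexadec-14-en-1-ol | C/C=C/CCCCCCCCCCCCCO
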